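**Conventions and assumptions**

- Locants follow the flavanone: ring C is O1, C2, C3, C4; ring A is C4a to C8a; ring B is the aryl group on C2. The side chain is C1″ (methine on C8) to C9″. Ar = 4-(methoxymethoxy)phenyl, MOM = methoxymethyl, TBS = tert-butyldimethylsilyl, Ipc = isopinocampheyl.
- Assumption: boronic acid 41 and the pentane solution of B-allyldiisopinocampheylborane of the (1S,2S,3S,5R)-Ipc series are bought.
- Remark: the spatial arrangement at C1″ and C7″ is the same from 5 and 18 onward. Their CIP descriptors change with the neighbours (C7″: S in 5, 6, 8 and R from 9 on; C1″: S in 18, 19, 24, R in 25, 26, 30–33, S from 34 on).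

## The problem

The target is a (2S)-flavanone whose ring A carbon C8 carries a 1,9-diarylnon-2-enyl chain. The methine C1″ is therefore bonded to three sp2 carbons: C8, an aryl ring and the E-alkene C2″=C3″. There are three stereocentres, C2, C1″ and C7″. C7″ is five bonds from C1″ and ring A lies between C1″ and C2, so none can control another and each needs its own source of asymmetry. C1″ has no heteroatom and is doubly benzylic and allylic; it is best set by chirality transfer from a carbinol and is lost in any step that makes it a cation, anion or radical. The flavanone C2 epimerises by retro-oxa-Michael opening in base, the C5 methoxy group peri to C4=O is cleaved by Lewis acids, and the alkene rules out hydrogenolysis. Ring A is a 1,3,5-trioxygenated benzene with three different oxygens: C8 sits between C8a (O1) and C7 (OH) and is para to C5 (OMe). That is the pattern a cyclobutenone–alkoxyalkyne benzannulation writes: C8a, C8, C7 and C6 from a 3-alkoxy-4-alkylcyclobutenone, C4a and C5 from methoxyacetylene. Ring A can thus be grown on an aliphatic acid that already holds C1″. The two oxygens flanking C8 differ only in which one has an acylated neighbour, so a single free phenol from the annulation makes acylation at C4a unambiguous.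

## Retrosynthesis

**43 to 42.** The five hydroxyl groups are unmasked last, in one protic-acid operation that removes three MOM ethers, the TBS ether and the tert-butyl ether of 42. Lewis acids and hydrogenolysis are excluded by the C5 methoxy group and the alkene. Base is excluded by C2.

**42 to 40 and 41.** The C2–C1′ bond is cut, calling for a rhodium-catalysed asymmetric conjugate arylation of chromone 40 with boronic acid 41. The neighbouring cut, O1–C2 by oxa-Michael closure of a 2′-hydroxychalcone, was set aside: unactivated chalcones with an electron-rich B ring cyclise with modest catalyst control, and thermodynamic closure gives both C2 epimers. Chromone 40 has no stereocentre at C2, and the forward step needs only face selection by the ligand and tolerance of ethers and the isolated alkene.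

**40 to 34 via 38, 37 and 36.** C2 comes from a formamide acetal and the C4a–C4 bond from an acylation ortho to the free phenol. Direct Friedel–Crafts acetylation cannot tell C4a from C6, and its Lewis acids would strip the ethers. A magnesium-phenoxide-templated formylation reacts only ortho to the free OH, and C8 is blocked, so 36 forms at C4a alone. Methyl addition and benzylic oxidation then give ketone 38.

**34 to 26 and 29 (key).** The C4a–C8a and C5–C6 bonds are cut, with C8–C8a re-formed in the ring closure. The alternative of attaching the chain to a preformed trioxygenated arene would create C1″ by ionic substitution without stereocontrol and with ambiguous ring regiochemistry. Precursor 26 has no aromatic ring A at all. The forward cascade must place methoxy para to C8 and leave C1″ and the alkene untouched.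

**26 to 19 and 23.** The four-membered ring is cut into aldoketene 25 (from acid 19 via chloride 24) and tert-butoxyethyne 23. The tert-butyl group is the one ynol ether substituent that can later be removed by protic acid. Alkyne 23 is traced to trichloroethylene 20, and methoxyethyne 29 to chloroacetal 27.

**19 to 14 and 15.** The C1″–C8 bond is cut by a Johnson–Claisen rearrangement of allylic alcohol 14 with orthoacetate 15, through ester 18. This turns the heteroatom-free centre C1″ into a carbinol problem and fixes the E-alkene in the same step. The forward reaction needs clean suprafacial transfer, with S at C3″ giving S at C1″.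

**14 to 9 and 11.** The carbinol comes from CBS reduction of enone 13. The C1″=C2″ bond of 13 comes from a Claisen–Schmidt condensation of methyl ketone 9 with aldehyde 11, which is made from 10.

**9 to 1.** Ketone 9 comes from cross-metathesis of homoallylic silyl ether 6 with enone 7 and hydrogenation of 8. Compound 6 comes from alcohol 5, whose C6″–C7″ bond and C7″ configuration are set by Brown allylation of aldehyde 3, made from 1 via 2. A reagent-controlled allylation was preferred to ketone reduction at C7″ because the two alkyl arms of that carbinol are too alike for a reducing catalyst to distinguish.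

## Roads not taken

**Alternative 1:** Hidden C2 symmetry. The C2″–C3″ and C7″–C8″ bonds are cut together: two equivalents of an (E)-2-arylvinylzinc nucleophile add to pentanedial A1 under one chiral amino alcohol ligand to give diene-diol A2.
- Merits: both carbinols come from one catalyst in one step, double addition amplifies the enantiomeric purity, and the whole C1″–C9″ chain appears at once. It would reach the stage of 14 in clearly fewer steps than the nine used here.
- Weak points: A2 must be desymmetrised by saturating one of two identical styrenes. The sense is also mismatched: the Claisen step needs the (S)-allylic carbinol while C7″ needs the arrangement that is R in A2, a relation that corresponds to the meso diol. One carbinol of A2 would have to be inverted on an ionisable cinnamyl system. A1 is handled as an aqueous oligomer, a poor partner for organozinc reagents.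
- Comparison: the chosen plan is longer here, but sets C7″ (step 3) and C3″ (step 9) independently with the required relative sense, with no statistical step and no inversion.

**Alternative 2:** Enzymatic oxygen insertion. The C7″–O bond is formed by a Baeyer–Villiger monooxygenase acting on racemic cyclopentanone A3 under dynamic kinetic resolution, giving δ-lactone A4.
- Merits: C7″ is set catalytically, and C3″ arrives at the acid oxidation level with the two chain ends differentiated. Opening A4 with a phosphonate anion would replace steps 3 to 6 and avoid a stoichiometric chiral borane.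
- Weak points: acceptance of the bulky arylethyl substituent is uncertain. Racemisation of a 2-alkylcyclopentanone is slow near neutral pH, so the resolution may stop at half conversion. Cofactor recycling and oxygen transfer complicate scale-up.
- Comparison: Alternative 2 is more economical for the C3″–C7″ unit but says nothing about ring A or C1″. The chosen plan offers a predictable allylboration of an unbranched aldehyde that needs no screening.

**Alternative 3:** Acylium closure at C4a. The C4–C4a bond is cut: the (S)-3-aryl-3-aryloxypropanoic acid A5 is activated as a mixed anhydride and closes onto C4a to give pentaacetate A6.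
- Merits: C2 is set before ring C forms and no bond to it is made or broken in the closure. The tether enforces attack at C4a, so the ortho-acylation question disappears. The closure is a classical reaction, and fewer steps follow ring A than in the chosen plan.
- Weak points: in A5 the aryloxy group is β to the acylium carbon and benzylic to an electron-rich ring, so elimination or ionisation can erase C2. Strong acid meets the C2″=C3″ alkene. Final deacetylation in base threatens C2. Above all, A5 presupposes ring A already carrying the chain with defined C1″, which requires an ionic arylation without stereocontrol and the differentiation of two equivalent phenols.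
- Comparison: Alternative 3 is more convergent and rests on better-documented ring chemistry. The chosen plan fixes C1″ and the oxygen pattern by construction.

Key step: step 15

## Route

Step 1
Reactants: 1 methyl 3-(4-hydroxyphenyl)propanoate
Product: 2 methyl 3-[4-(methoxymethoxy)phenyl]propanoate
Conditions: MOMCl, i-Pr2NEt, CH2Cl2, 0 °C → rt
Reagents that add atoms: chloromethyl methyl ether, COCCl
Why: O-alkylation of the phenol (MOM protection); the ester is inert under these conditions.

Step 2
Reactants: 2 methyl 3-[4-(methoxymethoxy)phenyl]propanoate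
Product: 3 3-[4-(methoxymethoxy)phenyl]propanal
Conditions: i-Bu2AlH (1.1 equiv), CH2Cl2, −78 °C; aq. potassium sodium tartrate
Reagents that add atoms: none
Why: Partial ester reduction; the tetrahedral aluminium hemiacetal is stable at −78 °C and releases the aldehyde only on work-up.

Step 3
Reactants: 3 3-[4-(methoxymethoxy)phenyl]propanal
Product: 5 (3S)-1-[4-(methoxymethoxy)phenyl]hex-5-en-3-ol, via diisopinocampheylborinate ester 4 (not isolated)
Conditions: B-allyldiisopinocampheylborane [(1S,2S,3S,5R)-Ipc series, from (−)-α-pinene, 1 M in pentane], Et2O, −78 °C; then NaOH (3 M), H2O2 (30 %), 0 °C → rt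
Reagents that add atoms: B-allyldiisopinocampheylborane, C=CCB([C@H]1C[C@H]2C[C@@H]([C@@H]1C)C2(C)C)[C@H]1C[C@H]2C[C@@H]([C@@H]1C)C2(C)C
Why: Brown allylboration through a closed chair transition state; the (−)-α-pinene-derived reagent should attack the Re face of an unbranched aliphatic aldehyde, giving the (3S)-alcohol, which is C7″ of the target. Oxidative work-up frees the alcohol from the borinate.

Step 4
Reactants: 5 (3S)-1-[4-(methoxymethoxy)phenyl]hex-5-en-3-ol
Product: 6 tert-butyl({(3S)-1-[4-(methoxymethoxy)phenyl]hex-5-en-3-yl}oxy)dimethylsilane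
Conditions: t-BuMe2SiCl, imidazole, DMF, rt
Reagents that add atoms: tert-butyldimethylsilyl chloride, CC(C)(C)[Si](C)(C)Cl
Why: Standard silylation of a secondary alcohol; the TBS ether withstands base, heat and organometallics and falls in the final acid step.

Step 5
Reactants: 6 tert-butyl({(3S)-1-[4-(methoxymethoxy)phenyl]hex-5-en-3-yl}oxy)dimethylsilane; 7 but-3-en-2-one
Product: 8 (3E,6S)-6-[(tert-butyldimethylsilyl)oxy]-8-[4-(methoxymethoxy)phenyl]oct-3-en-2-one
Conditions: second-generation Grubbs catalyst RuCl2(=CHPh)(PCy3)(H2IMes) (3 mol %), 7 (4 equiv), CH2Cl2, 40 °C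
Reagents that add atoms: none
Why: Cross-metathesis of a terminal alkene with an electron-poor vinyl ketone is selective for the E cross product, and excess 7 suppresses homodimer of 6.

Step 6
Reactants: 8 (3E,6S)-6-[(tert-butyldimethylsilyl)oxy]-8-[4-(methoxymethoxy)phenyl]oct-3-en-2-one
Product: 9 (6R)-6-[(tert-butyldimethylsilyl)oxy]-8-[4-(methoxymethoxy)phenyl]octan-2-one
Conditions: H2 (1 atm), palladium on carbon (Pd/C, 10 %), EtOAc, rt
Reagents that add atoms: none
Why: Heterogeneous hydrogenation of the conjugated alkene; ketone, aryl MOM ether and silyl ether are not reduced at 1 atm. The descriptor changes to R only through CIP priorities.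

Step 7
Reactants: 10 4-hydroxybenzaldehyde
Product: 11 4-(methoxymethoxy)benzaldehyde
Conditions: MOMCl, i-Pr2NEt, CH2Cl2, 0 °C → rt
Reagents that add atoms: chloromethyl methyl ether, COCCl
Why: MOM protection of the phenol; the aldehyde does not react.

Step 8
Reactants: 9 (6R)-6-[(tert-butyldimethylsilyl)oxy]-8-[4-(methoxymethoxy)phenyl]octan-2-one; 11 4-(methoxymethoxy)benzaldehyde
Product: 13 (1E,7R)-7-[(tert-butyldimethylsilyl)oxy]-1,9-bis[4-(methoxymethoxy)phenyl]non-1-en-3-one, via β-hydroxy ketone 12 (not isolated)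
Conditions: NaOH (10 % aq), EtOH, rt
Reagents that add atoms: none
Why: Claisen–Schmidt condensation; under hydroxide a methyl alkyl ketone reacts at the methyl group with a non-enolisable aryl aldehyde, and dehydration of the aldol gives the conjugated E-enone.

Step 9
Reactants: 13 (1E,7R)-7-[(tert-butyldimethylsilyl)oxy]-1,9-bis[4-(methoxymethoxy)phenyl]non-1-en-3-one
Product: 14 (1E,3S,7R)-7-[(tert-butyldimethylsilyl)oxy]-1,9-bis[4-(methoxymethoxy)phenyl]non-1-en-3-ol
Conditions: (R)-2-methyl-CBS-oxazaborolidine (0.2 equiv), BH3·SMe2, THF, −30 °C; MeOH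
Reagents that add atoms: none
Why: CBS reduction; the arylvinyl group acts as the large substituent, so the (R)-catalyst should give the (3S)-allylic alcohol with 1,2-selectivity.

Step 10
Reactants: 14 (1E,3S,7R)-7-[(tert-butyldimethylsilyl)oxy]-1,9-bis[4-(methoxymethoxy)phenyl]non-1-en-3-ol; 15 triethyl orthoacetate
Product: 18 ethyl (3S,4E,9R)-9-[(tert-butyldimethylsilyl)oxy]-3,11-bis[4-(methoxymethoxy)phenyl]undec-4-enoate, via mixed orthoester 16 (not isolated), via ketene acetal 17 (not isolated)
Conditions: 15 (6 equiv), EtCO2H (5 mol %), xylene, 135 °C, EtOH distilled off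
Reagents that add atoms: none
Why: Johnson–Claisen rearrangement through a chair transition state with the C4″ chain equatorial; the new C–C bond forms on the face from which oxygen leaves, so the (3S,E)-alcohol should give (S)-C1″ and the E-alkene C2″=C3″.

Step 11
Reactants: 18 ethyl (3S,4E,9R)-9-[(tert-butyldimethylsilyl)oxy]-3,11-bis[4-(methoxymethoxy)phenyl]undec-4-enoate
Product: 19 (3S,4E,9R)-9-[(tert-butyldimethylsilyl)oxy]-3,11-bis[4-(methoxymethoxy)phenyl]undec-4-enoic acid
Conditions: LiOH, THF–MeOH–H2O, rt; HCl (1 M) to pH 4 at 0 °C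
Reagents that add atoms: lithium hydroxide, [Li+].[OH-]
Why: Saponification; C1″ is β to the carboxyl group and not enolisable, and the secondary silyl ether and MOM ethers tolerate aqueous hydroxide.

Step 12
Reactants: 20 trichloroethylene
Product: 23 tert-butoxyethyne, via (E)-1-tert-butoxy-1,2-dichloroethene 21 (not isolated), via lithium tert-butoxyacetylide 22 (not isolated)
Conditions: KH, t-BuOH, THF, 0 °C; 20, −50 °C → rt; n-BuLi (2.2 equiv), −78 → −40 °C; MeOH, −78 °C; distilled into cold pentane
Reagents that add atoms: tert-butanol, CC(C)(C)O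
Why: Known ynol ether synthesis: tert-butoxide adds to dichloroacetylene formed in situ, then n-BuLi effects elimination and chlorine–lithium exchange to the lithium acetylide, which is protonated.

Step 13
Reactants: 19 (3S,4E,9R)-9-[(tert-butyldimethylsilyl)oxy]-3,11-bis[4-(methoxymethoxy)phenyl]undec-4-enoic acid; 23 tert-butoxyethyne
Product: 26 3-tert-butoxy-4-[(1R,2E,7R)-7-[(tert-butyldimethylsilyl)oxy]-1,9-bis[4-(methoxymethoxy)phenyl]non-2-en-1-yl]cyclobut-2-en-1-one (both C4 epimers), via acid chloride 24 (not isolated), via aldoketene 25 (not isolated)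
Conditions: Me2C=C(Cl)NMe2 (1.2 equiv), CH2Cl2, 0 °C → rt; then slow addition to 23 (3 equiv), Et3N (1.5 equiv), CH2Cl2, 0 °C → rt
Reagents that add atoms: none
Why: The neutral chloroenamine makes the acid chloride without HCl, and Et3N generates the aldoketene, which undergoes [2+2] cycloaddition with the ynol ether. The nucleophilic CH carbon of 23 bonds to the ketene carbonyl carbon, giving the 3-alkoxy-4-alkylcyclobutenone. The one-carbon link between ketene and alkene rules out an intramolecular [2+2].

Step 14
Reactants: 27 2-chloro-1,1-dimethoxyethane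
Product: 29 methoxyethyne, via sodium methoxyacetylide 28 (not isolated)
Conditions: NaNH2 (3 equiv), liquid NH3, −33 °C; aq. NaCl, −70 °C; distilled (bp about 23 °C) into cold toluene
Reagents that add atoms: none
Why: Known preparation: twofold elimination (HCl, then methanol) with NaNH2 gives the sodium acetylide, which is protonated on aqueous quench.

Step 15
Reactants: 26 3-tert-butoxy-4-[(1R,2E,7R)-7-[(tert-butyldimethylsilyl)oxy]-1,9-bis[4-(methoxymethoxy)phenyl]non-2-en-1-yl]cyclobut-2-en-1-one; 29 methoxyethyne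
Product: 34 3-tert-butoxy-5-methoxy-2-[(1S,2E,7R)-7-[(tert-butyldimethylsilyl)oxy]-1,9-bis[4-(methoxymethoxy)phenyl]non-2-en-1-yl]phenol, via vinylketene 30 (not isolated), via 4-alkenylcyclobutenone 31 (not isolated), via dienylketene 32 (not isolated), via cyclohexa-2,4-dienone 33 (not isolated)
Conditions: 29 (5 equiv), toluene, sealed tube, 80 °C then 110 °C; then K2CO3, MeOH, rt
Reagents that add atoms: none
Why: Danheiser benzannulation: conrotatory 4π opening of 26 gives vinylketene 30, with the C4 substituent rotating outward so that the ring stereocentre is erased and C1″ lies away from the ketene; the nucleophilic CH carbon of 29 then attacks the ketene carbonyl carbon in a regioselective [2+2] cycloaddition to give 31, forming C8a–C4a and C6–C5. A second 4π opening gives dienylketene 32, which closes ring A by thermal disrotatory 6π electrocyclisation (C8–C8a) to dienone 33 and tautomerises to the phenol; the transient sp3 carbon C8 becomes aromatic, so no new stereocentre arises. The closest known reaction type is the benzannulation of 3-alkyl- and 4-substituted cyclobutenones with methoxy- or ethoxyacetylene to resorcinol monoethers; the 3-alkoxy-4-alkyl partner is an extension of that substrate class. The step needs methoxy para to C8, which follows from the matched polarity of the ketene carbon and the ynol ether β-carbon. It also needs the ketene to choose the alkyne over the C2″=C3″ alkene, which the trans placement of the side chain in 30 and the excess of the more nucleophilic alkyne should secure. Outward rotation also keeps the C1″–H bond away from the ketene, so a 1,5-hydrogen shift is not expected and the configuration from step 10 is carried through. Methoxyethyne cannot lose an alkene by a retro-ene path at these temperatures, and the K2CO3/MeOH treatment returns any aryl ester formed when the product phenol captures a ketene.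

Step 16
Reactants: 34 3-tert-butoxy-5-methoxy-2-[(1S,2E,7R)-7-[(tert-butyldimethylsilyl)oxy]-1,9-bis[4-(methoxymethoxy)phenyl]non-2-en-1-yl]phenol
Product: 36 4-tert-butoxy-2-hydroxy-6-methoxy-3-[(1S,2E,7R)-7-[(tert-butyldimethylsilyl)oxy]-1,9-bis[4-(methoxymethoxy)phenyl]non-2-en-1-yl]benzaldehyde, via salicyl alcohol 35 (not isolated)
Conditions: MgCl2, Et3N, (CH2O)n, MeCN, 75 °C; aq. NH4Cl
Reagents that add atoms: paraformaldehyde (formaldehyde source), C=O
Why: Casnati–Skattebøl ortho-formylation: the magnesium phenoxide delivers formaldehyde only to the ortho position, a second formaldehyde oxidises the benzylic alkoxide by hydride transfer, and C8 is blocked, so only C4a reacts.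

Step 17
Reactants: 36 4-tert-butoxy-2-hydroxy-6-methoxy-3-[(1S,2E,7R)-7-[(tert-butyldimethylsilyl)oxy]-1,9-bis[4-(methoxymethoxy)phenyl]non-2-en-1-yl]benzaldehyde
Product: 37 1-{4-tert-butoxy-2-hydroxy-6-methoxy-3-[(1S,2E,7R)-7-[(tert-butyldimethylsilyl)oxy]-1,9-bis[4-(methoxymethoxy)phenyl]non-2-en-1-yl]phenyl}ethan-1-ol (both carbinol epimers)
Conditions: MeMgBr (3 equiv), THF, −20 → 0 °C; aq. NH4Cl
Reagents that add atoms: methylmagnesium bromide, C[Mg]Br
Why: Grignard addition to the aldehyde after deprotonation of the phenol; the reagent is not basic enough to remove the C1″ hydrogen, and the new carbinol centre is removed in step 18.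

Step 18
Reactants: 37 1-{4-tert-butoxy-2-hydroxy-6-methoxy-3-[(1S,2E,7R)-7-[(tert-butyldimethylsilyl)oxy]-1,9-bis[4-(methoxymethoxy)phenyl]non-2-en-1-yl]phenyl}ethan-1-ol
Product: 38 1-{4-tert-butoxy-2-hydroxy-6-methoxy-3-[(1S,2E,7R)-7-[(tert-butyldimethylsilyl)oxy]-1,9-bis[4-(methoxymethoxy)phenyl]non-2-en-1-yl]phenyl}ethan-1-one
Conditions: MnO2 (activated, 15 equiv), CH2Cl2, rt
Reagents that add atoms: none
Why: Selective oxidation of a benzylic alcohol by MnO2 under neutral conditions; the hydrogen-bonded phenol and the isolated alkene are not touched.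

Step 19
Reactants: 38 1-{4-tert-butoxy-2-hydroxy-6-methoxy-3-[(1S,2E,7R)-7-[(tert-butyldimethylsilyl)oxy]-1,9-bis[4-(methoxymethoxy)phenyl]non-2-en-1-yl]phenyl}ethan-1-one
Product: 40 7-tert-butoxy-5-methoxy-8-[(1S,2E,7R)-7-[(tert-butyldimethylsilyl)oxy]-1,9-bis[4-(methoxymethoxy)phenyl]non-2-en-1-yl]-4H-chromen-4-one, via enaminone 39 (not isolated)
Conditions: Me2NCH(OMe)2, toluene, 95 °C; evaporate; AcOH, 70 °C
Reagents that add atoms: N,N-dimethylformamide dimethyl acetal, COC(OC)N(C)C
Why: Standard chromone synthesis: the methyl ketone condenses with the formamide acetal to the enaminone, and mild acid triggers 6-endo addition of the phenol and loss of dimethylamine; no strong base or Lewis acid is involved.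

Step 20
Reactants: 40 7-tert-butoxy-5-methoxy-8-[(1S,2E,7R)-7-[(tert-butyldimethylsilyl)oxy]-1,9-bis[4-(methoxymethoxy)phenyl]non-2-en-1-yl]-4H-chromen-4-one; 41 4-(methoxymethoxy)phenylboronic acid
Product: 42 (2S)-7-tert-butoxy-5-methoxy-2-[4-(methoxymethoxy)phenyl]-8-[(1S,2E,7R)-7-[(tert-butyldimethylsilyl)oxy]-1,9-bis[4-(methoxymethoxy)phenyl]non-2-en-1-yl]chroman-4-one
Conditions: [Rh(OH)(cod)]2 (2.5 mol %), (S)-MeO-F12-BIPHEP [(S)-2,2′-bis{bis(3,4,5-trifluorophenyl)phosphino}-6,6′-dimethoxybiphenyl] (5.5 mol %), 41 (3 equiv), toluene–H2O (10:1), 40 °C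
Reagents that add atoms: none
Why: Hayashi–Miyaura asymmetric 1,4-addition of an arylrhodium species to the chromone, with C2 set by the ligand alone. The (S)-ligand is chosen by analogy with cyclic enones, where (S)-biaryl bisphosphines deliver the aryl group to the face that corresponds to (2S) here; this sense is to be confirmed on a model chromone. The electron-poor phosphine disfavours 1,2-addition to the product ketone.

Step 21
Reactants: 42 (2S)-7-tert-butoxy-5-methoxy-2-[4-(methoxymethoxy)phenyl]-8-[(1S,2E,7R)-7-[(tert-butyldimethylsilyl)oxy]-1,9-bis[4-(methoxymethoxy)phenyl]non-2-en-1-yl]chroman-4-one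
Product: 43 (2S)-7-hydroxy-2-(4-hydroxyphenyl)-8-[(1S,2E,7R)-7-hydroxy-1,9-bis(4-hydroxyphenyl)non-2-en-1-yl]-5-methoxychroman-4-one
Conditions: HCl (3 M in MeOH), THF, 0 → 30 °C
Reagents that add atoms: none
Why: Protic acidolysis cleaves the three aryl MOM acetals, the secondary TBS ether and the aryl tert-butyl ether, with methanol trapping the cations. The aryl methyl ether is stable to protic acid, and the flavanone C2 is expected to hold in the absence of base.

## Compound list

1 | methyl 3-(4-hydroxyphenyl)propanoate | COC(=O)CCc1ccc(O)cc1 | starting material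
2 | methyl 3-[4-(methoxymethoxy)phenyl]propanoate | COCOc1ccc(CCC(=O)OC)cc1 | intermediate
3 | 3-[4-(methoxymethoxy)phenyl]propanal | COCOc1ccc(CCC=O)cc1 | intermediate
4 | diisopinocampheylborinate ester of 5 (not isolated) | C=CC[C@@H](OB([C@H]1C[C@H]2C[C@@H]([C@@H]1C)C2(C)C)[C@H]1C[C@H]2C[C@@H]([C@@H]1C)C2(C)C)CCc1ccc(OCOC)cc1 | intermediate
5 | (3S)-1-[4-(methoxymethoxy)phenyl]hex-5-en-3-ol | C=CC[C@@H](O)CCc1ccc(OCOC)cc1 | intermediate
6 | tert-butyl({(3S)-1-[4-(methoxymethoxy)phenyl]hex-5-en-3-yl}oxy)dimethylsilane | C=CC[C@@H](O[Si](C)(C)C(C)(C)C)CCc1ccc(OCOC)cc1 | intermediate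
7 | but-3-en-2-one | CC(=O)C=C | starting material
8 | (3E,6S)-6-[(tert-butyldimethylsilyl)oxy]-8-[4-(methoxymethoxy)phenyl]oct-3-en-2-one | CC(=O)/C=C/C[C@@H](O[Si](C)(C)C(C)(C)C)CCc1ccc(OCOC)cc1 | intermediate
9 | (6R)-6-[(tert-butyldimethylsilyl)oxy]-8-[4-(methoxymethoxy)phenyl]octan-2-one | CC(=O)CCC[C@@H](O[Si](C)(C)C(C)(C)C)CCc1ccc(OCOC)cc1 | intermediate
10 | 4-hydroxybenzaldehyde | O=Cc1ccc(O)cc1 | starting material
11 | 4-(methoxymethoxy)benzaldehyde | COCOc1ccc(C=O)cc1 | intermediate
12 | (7R)-7-[(tert-butyldimethylsilyl)oxy]-1-hydroxy-1,9-bis[4-(methoxymethoxy)phenyl]nonan-3-one, C1 epimers (not isolated) | COCOc1ccc(C(O)CC(=O)CCC[C@@H](O[Si](C)(C)C(C)(C)C)CCc2ccc(OCOC)cc2)cc1 | intermediate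
13 | (1E,7R)-7-[(tert-butyldimethylsilyl)oxy]-1,9-bis[4-(methoxymethoxy)phenyl]non-1-en-3-one | COCOc1ccc(/C=C/C(=O)CCC[C@@H](O[Si](C)(C)C(C)(C)C)CCc2ccc(OCOC)cc2)cc1 | intermediate
14 | (1E,3S,7R)-7-[(tert-butyldimethylsilyl)oxy]-1,9-bis[4-(methoxymethoxy)phenyl]non-1-en-3-ol | COCOc1ccc(/C=C/[C@@H](O)CCC[C@@H](O[Si](C)(C)C(C)(C)C)CCc2ccc(OCOC)cc2)cc1 | intermediate
15 | triethyl orthoacetate | CCOC(C)(OCC)OCC | starting material
16 | mixed orthoester of 14: the 3-O-(1,1-diethoxyethyl) ether (not isolated) | COCOc1ccc(/C=C/[C@@H](OC(C)(OCC)OCC)CCC[C@@H](O[Si](C)(C)C(C)(C)C)CCc2ccc(OCOC)cc2)cc1 | intermediate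
17 | ketene acetal of 14: the 3-O-(1-ethoxyvinyl) ether (not isolated) | COCOc1ccc(/C=C/[C@@H](OC(=C)OCC)CCC[C@@H](O[Si](C)(C)C(C)(C)C)CCc2ccc(OCOC)cc2)cc1 | intermediate
18 | ethyl (3S,4E,9R)-9-[(tert-butyldimethylsilyl)oxy]-3,11-bis[4-(methoxymethoxy)phenyl]undec-4-enoate | CCOC(=O)C[C@@H](/C=C/CCC[C@@H](O[Si](C)(C)C(C)(C)C)CCc1ccc(OCOC)cc1)c1ccc(OCOC)cc1 | intermediate
19 | (3S,4E,9R)-9-[(tert-butyldimethylsilyl)oxy]-3,11-bis[4-(methoxymethoxy)phenyl]undec-4-enoic acid | OC(=O)C[C@@H](/C=C/CCC[C@@H](O[Si](C)(C)C(C)(C)C)CCc1ccc(OCOC)cc1)c1ccc(OCOC)cc1 | intermediate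
20 | trichloroethylene | ClC=C(Cl)Cl | starting material
21 | (E)-1-tert-butoxy-1,2-dichloroethene (not isolated) | CC(C)(C)O/C(Cl)=C\Cl | intermediate
22 | lithium tert-butoxyacetylide (not isolated) | [Li+].[C-]#COC(C)(C)C | intermediate
23 | tert-butoxyethyne | C#COC(C)(C)C | intermediate
24 | acid chloride of 19 (not isolated) | ClC(=O)C[C@@H](/C=C/CCC[C@@H](O[Si](C)(C)C(C)(C)C)CCc1ccc(OCOC)cc1)c1ccc(OCOC)cc1 | intermediate
25 | aldoketene from 24: (3R,4E,9R)-9-[(tert-butyldimethylsilyl)oxy]-3,11-bis[4-(methoxymethoxy)phenyl]undeca-1,4-dien-1-one (not isolated) | O=C=C[C@@H](/C=C/CCC[C@@H](O[Si](C)(C)C(C)(C)C)CCc1ccc(OCOC)cc1)c1ccc(OCOC)cc1 | intermediate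
26 | 3-tert-butoxy-4-[(1R,2E,7R)-7-[(tert-butyldimethylsilyl)oxy]-1,9-bis[4-(methoxymethoxy)phenyl]non-2-en-1-yl]cyclobut-2-en-1-one, both C4 epimers | O=C1C=C(OC(C)(C)C)C1[C@@H](/C=C/CCC[C@@H](O[Si](C)(C)C(C)(C)C)CCc1ccc(OCOC)cc1)c1ccc(OCOC)cc1 | intermediate
27 | 2-chloro-1,1-dimethoxyethane | COC(CCl)OC | starting material
28 | sodium methoxyacetylide (not isolated) | [Na+].[C-]#COC | intermediate
29 | methoxyethyne | C#COC | intermediate
30 | vinylketene from ring opening of 26, side chain trans to the ketene carbon (not isolated) | O=C=C/C(OC(C)(C)C)=C/[C@@H](/C=C/CCC[C@@H](O[Si](C)(C)C(C)(C)C)CCc1ccc(OCOC)cc1)c1ccc(OCOC)cc1 | intermediate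
31 | 3-methoxy-4-(2-tert-butoxyalkenyl)cyclobut-2-en-1-one, the [2+2] adduct of 30 and 29 (not isolated) | O=C1C=C(OC)C1/C(OC(C)(C)C)=C/[C@@H](/C=C/CCC[C@@H](O[Si](C)(C)C(C)(C)C)CCc1ccc(OCOC)cc1)c1ccc(OCOC)cc1 | intermediate
32 | dienylketene from ring opening of 31 (not isolated) | O=C=C/C(OC)=C\C(OC(C)(C)C)=C\[C@@H](/C=C/CCC[C@@H](O[Si](C)(C)C(C)(C)C)CCc1ccc(OCOC)cc1)c1ccc(OCOC)cc1 | intermediate
33 | 5-tert-butoxy-3-methoxy-6-substituted cyclohexa-2,4-dien-1-one, keto tautomer of 34 (not isolated) | O=C1C=C(OC)C=C(OC(C)(C)C)C1[C@@H](/C=C/CCC[C@@H](O[Si](C)(C)C(C)(C)C)CCc1ccc(OCOC)cc1)c1ccc(OCOC)cc1 | intermediate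
34 | 3-tert-butoxy-5-methoxy-2-[(1S,2E,7R)-7-[(tert-butyldimethylsilyl)oxy]-1,9-bis[4-(methoxymethoxy)phenyl]non-2-en-1-yl]phenol | COc1cc(O)c([C@@H](/C=C/CCC[C@@H](O[Si](C)(C)C(C)(C)C)CCc2ccc(OCOC)cc2)c2ccc(OCOC)cc2)c(OC(C)(C)C)c1 | intermediate
35 | 6-(hydroxymethyl) derivative of 34, a salicyl alcohol (not isolated) | COc1cc(OC(C)(C)C)c([C@@H](/C=C/CCC[C@@H](O[Si](C)(C)C(C)(C)C)CCc2ccc(OCOC)cc2)c2ccc(OCOC)cc2)c(O)c1CO | intermediate
36 | 4-tert-butoxy-2-hydroxy-6-methoxy-3-[(1S,2E,7R)-7-[(tert-butyldimethylsilyl)oxy]-1,9-bis[4-(methoxymethoxy)phenyl]non-2-en-1-yl]benzaldehyde | COc1cc(OC(C)(C)C)c([C@@H](/C=C/CCC[C@@H](O[Si](C)(C)C(C)(C)C)CCc2ccc(OCOC)cc2)c2ccc(OCOC)cc2)c(O)c1C=O | intermediate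
37 | 1-{4-tert-butoxy-2-hydroxy-6-methoxy-3-[(1S,2E,7R)-side chain]phenyl}ethan-1-ol, both carbinol epimers | COc1cc(OC(C)(C)C)c([C@@H](/C=C/CCC[C@@H](O[Si](C)(C)C(C)(C)C)CCc2ccc(OCOC)cc2)c2ccc(OCOC)cc2)c(O)c1C(C)O | intermediate
38 | 1-{4-tert-butoxy-2-hydroxy-6-methoxy-3-[(1S,2E,7R)-side chain]phenyl}ethan-1-one | COc1cc(OC(C)(C)C)c([C@@H](/C=C/CCC[C@@H](O[Si](C)(C)C(C)(C)C)CCc2ccc(OCOC)cc2)c2ccc(OCOC)cc2)c(O)c1C(C)=O | intermediate
39 | (E)-3-(dimethylamino)-1-{4-tert-butoxy-2-hydroxy-6-methoxy-3-[(1S,2E,7R)-side chain]phenyl}prop-2-en-1-one (not isolated) | COc1cc(OC(C)(C)C)c([C@@H](/C=C/CCC[C@@H](O[Si](C)(C)C(C)(C)C)CCc2ccc(OCOC)cc2)c2ccc(OCOC)cc2)c(O)c1C(=O)/C=C/N(C)C | intermediate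
40 | 7-tert-butoxy-5-methoxy-8-[(1S,2E,7R)-7-[(tert-butyldimethylsilyl)oxy]-1,9-bis[4-(methoxymethoxy)phenyl]non-2-en-1-yl]-4H-chromen-4-one | COc1cc(OC(C)(C)C)c([C@@H](/C=C/CCC[C@@H](O[Si](C)(C)C(C)(C)C)CCc2ccc(OCOC)cc2)c2ccc(OCOC)cc2)c2occc(=O)c12 | intermediate
41 | 4-(methoxymethoxy)phenylboronic acid | COCOc1ccc(B(O)O)cc1 | starting material
42 | (2S)-7-tert-butoxy-5-methoxy-2-[4-(methoxymethoxy)phenyl]-8-[(1S,2E,7R)-7-[(tert-butyldimethylsilyl)oxy]-1,9-bis[4-(methoxymethoxy)phenyl]non-2-en-1-yl]chroman-4-one | COc1cc(OC(C)(C)C)c([C@@H](/C=C/CCC[C@@H](O[Si](C)(C)C(C)(C)C)CCc2ccc(OCOC)cc2)c2ccc(OCOC)cc2)c2c1C(=O)C[C@@H](c1ccc(OCOC)cc1)O2 | intermediate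
43 | (2S)-7-hydroxy-2-(4-hydroxyphenyl)-8-[(1S,2E,7R)-7-hydroxy-1,9-bis(4-hydroxyphenyl)non-2-en-1-yl]-5-methoxychroman-4-one | COc1cc(O)c([C@@H](/C=C/CCC[C@@H](O)CCc2ccc(O)cc2)c2ccc(O)cc2)c2c1C(=O)C[C@@H](c1ccc(O)cc1)O2 | target

## Step count and risk

Total: 21 steps. Longest linear sequence: 18 steps (1–6, 8–11, 13, 15–21). Steps 7, 12 and 14 are one-step side branches.

**Step 15 (key step).** The vinylogous-ester stabilisation of 26 may raise the barrier of the first ring opening. The temperature then needed could cause loss of isobutene from the tert-butyl enol ether and oligomerisation of 29, or favour inward rotation followed by a hydrogen shift from C1″.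
Fallback, from 26 back to 34: vinylketene 30 is generated at low temperature by elimination. Methoxide (NaOMe, MeOH, 0 °C) opens the ring of 26 to the methyl (2E)-3-tert-butoxy-4-substituted but-2-enoate F1. LiOH gives the corresponding enoic acid F2, and Me2C=C(Cl)NMe2 gives its acid chloride F3. Et3N in the presence of 29 at 0 °C → rt effects 1,4-dehydrochlorination to 30, which is trapped as 31; warming to 80 °C takes 31 through 32 and 33 to 34.

**Step 13.** Self-condensation of the aldoketene 25 and thermal fragmentation of 23 may outrun the cross [2+2]. Amine-mediated migration of the ring double bond toward C8 would give the regioisomeric cyclobutenone.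
Fallback, from 18 back to 26: a halogen-activated ketene is used. LiN(i-Pr)2 at −78 °C followed by C2Cl6 converts 18 into the ethyl 2-chloro ester F4, and LiOH gives the 2-chloro acid F5. The chloroenamine gives the 2-chloro acid chloride F6, and Et3N with 23 generates the alkyl(chloro)ketene F7. This more electrophilic ketene cycloadds to give the 4-chloro-3-tert-butoxycyclobutenone F8. Zn, AcOH and TMEDA in EtOH remove the chlorine and give 26.

**Step 10.** Acid-catalysed ionisation of the electron-rich arylallyl carbinol before rearrangement would erode chirality transfer to C1″ and allow 1,3-transposition of oxygen.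
Fallback, from 14 back to 19: an Ireland–Claisen rearrangement under basic conditions. Ac2O/pyridine gives the allylic acetate F9. LiN(i-Pr)2 and t-BuMe2SiCl in THF–DMPU at −78 °C give the silyl ketene acetal F10, which rearranges on warming to the silyl ester F11. Aqueous work-up gives 19 directly.

**Step 20.** Carbometalation of the electron-rich 5-alkoxychromone may be slow, allowing protodeboronation of 41 to compete. Face selection may be insufficient, or a second aryl group may add to the product ketone.
Fallback, from 38 back to 42: the ring is closed by O1–C2 bond formation. Claisen–Schmidt condensation of 38 with 11 (KOH, EtOH) gives the 2′-hydroxychalcone F12. Intramolecular oxa-Michael addition under a quinine-derived bifunctional thiourea (or NaOAc in EtOH) gives 42 together with its (2R)-epimer F13. The epimers are separated by chromatography, and F13 is returned to the equilibrium through F12.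

**Step 21.** Acid may promote retro-oxa-Michael opening and re-closure at C2 (epimerisation), and tert-butyl or methoxymethyl cations may be captured by the electron-rich C6 of ring A.
Fallback, from 40 back to 43: the order is reversed so that no deprotection follows the creation of C2. HCl/MeOH on 40 gives the fully deprotected chromone F14, which has no labile stereocentre in ring C. The step 20 catalyst then adds commercial 4-hydroxyphenylboronic acid to give 43 directly.

## Further compounds

F1 | step 15 | methyl (2E)-3-tert-butoxy-4-substituted but-2-enoate from methanolysis of 26 | COC(=O)/C=C(/OC(C)(C)C)C[C@@H](/C=C/CCC[C@@H](O[Si](C)(C)C(C)(C)C)CCc1ccc(OCOC)cc1)c1ccc(OCOC)cc1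
F2 | step 15 | (2E)-3-tert-butoxy-4-substituted but-2-enoic acid | OC(=O)/C=C(/OC(C)(C)C)C[C@@H](/C=C/CCC[C@@H](O[Si](C)(C)C(C)(C)C)CCc1ccc(OCOC)cc1)c1ccc(OCOC)cc1
F3 | step 15 | acid chloride of F2 | ClC(=O)/C=C(/OC(C)(C)C)C[C@@H](/C=C/CCC[C@@H](O[Si](C)(C)C(C)(C)C)CCc1ccc(OCOC)cc1)c1ccc(OCOC)cc1
F4 | step 13 | ethyl 2-chloro derivative of 18 (C2 epimers) | CCOC(=O)C(Cl)[C@@H](/C=C/CCC[C@@H](O[Si](C)(C)C(C)(C)C)CCc1ccc(OCOC)cc1)c1ccc(OCOC)cc1
F5 | step 13 | 2-chloro derivative of acid 19 | OC(=O)C(Cl)[C@@H](/C=C/CCC[C@@H](O[Si](C)(C)C(C)(C)C)CCc1ccc(OCOC)cc1)c1ccc(OCOC)cc1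
F6 | step 13 | 2-chloro acid chloride from F5 | ClC(=O)C(Cl)[C@@H](/C=C/CCC[C@@H](O[Si](C)(C)C(C)(C)C)CCc1ccc(OCOC)cc1)c1ccc(OCOC)cc1
F7 | step 13 | alkyl(chloro)ketene from F6 | O=C=C(Cl)[C@@H](/C=C/CCC[C@@H](O[Si](C)(C)C(C)(C)C)CCc1ccc(OCOC)cc1)c1ccc(OCOC)cc1
F8 | step 13 | 4-chloro derivative of cyclobutenone 26 | O=C1C=C(OC(C)(C)C)C1(Cl)[C@@H](/C=C/CCC[C@@H](O[Si](C)(C)C(C)(C)C)CCc1ccc(OCOC)cc1)c1ccc(OCOC)cc1
F9 | step 10 | acetate of allylic alcohol 14 | COCOc1ccc(/C=C/[C@@H](OC(C)=O)CCC[C@@H](O[Si](C)(C)C(C)(C)C)CCc2ccc(OCOC)cc2)cc1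
F10 | step 10 | tert-butyldimethylsilyl ketene acetal of F9 | COCOc1ccc(/C=C/[C@@H](OC(=C)O[Si](C)(C)C(C)(C)C)CCC[C@@H](O[Si](C)(C)C(C)(C)C)CCc2ccc(OCOC)cc2)cc1
F11 | step 10 | tert-butyldimethylsilyl ester of acid 19 | CC(C)(C)[Si](C)(C)OC(=O)C[C@@H](/C=C/CCC[C@@H](O[Si](C)(C)C(C)(C)C)CCc1ccc(OCOC)cc1)c1ccc(OCOC)cc1
F12 | step 20 | 2′-hydroxychalcone from 38 and 11 | COc1cc(OC(C)(C)C)c([C@@H](/C=C/CCC[C@@H](O[Si](C)(C)C(C)(C)C)CCc2ccc(OCOC)cc2)c2ccc(OCOC)cc2)c(O)c1C(=O)/C=C/c1ccc(OCOC)cc1
F13 | step 20 | (2R)-epimer of 42 | COc1cc(OC(C)(C)C)c([C@@H](/C=C/CCC[C@@H](O[Si](C)(C)C(C)(C)C)CCc2ccc(OCOC)cc2)c2ccc(OCOC)cc2)c2c1C(=O)C[C@H](c1ccc(OCOC)cc1)O2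
F14 | step 21 | 7-hydroxy-8-[(1S,2E,7R)-7-hydroxy-1,9-bis(4-hydroxyphenyl)non-2-en-1-yl]-5-methoxy-4H-chromen-4-one | COc1cc(O)c([C@@H](/C=C/CCC[C@@H](O)CCc2ccc(O)cc2)c2ccc(O)cc2)c2occc(=O)c12
A1 | alternative 1 | pentanedial | O=CCCCC=O
A2 | alternative 1 | (1E,3R,7R,8E)-1,9-bis[4-(methoxymethoxy)phenyl]nona-1,8-diene-3,7-diol | O[C@H](CCC[C@@H](O)/C=C/c1ccc(OCOC)cc1)/C=C/c1ccc(OCOC)cc1
A3 | alternative 2 | racemic 2-{2-[4-(methoxymethoxy)phenyl]ethyl}cyclopentan-1-one | O=C1CCCC1CCc1ccc(OCOC)cc1
A4 | alternative 2 | (R)-6-{2-[4-(methoxymethoxy)phenyl]ethyl}tetrahydro-2H-pyran-2-one | O=C1CCC[C@H](CCc2ccc(OCOC)cc2)O1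
A5 | alternative 3 | (3S)-3-(4-acetoxyphenyl)-3-{3-acetoxy-5-methoxy-2-[(1S,2E,7R)-7-acetoxy-1,9-bis(4-acetoxyphenyl)non-2-en-1-yl]phenoxy}propanoic acid | COc1cc(OC(C)=O)c([C@@H](/C=C/CCC[C@@H](OC(C)=O)CCc2ccc(OC(C)=O)cc2)c2ccc(OC(C)=O)cc2)c(O[C@@H](CC(O)=O)c2ccc(OC(C)=O)cc2)c1
A6 | alternative 3 | pentaacetate of 43 | COc1cc(OC(C)=O)c([C@@H](/C=C/CCC[C@@H](OC(C)=O)CCc2ccc(OC(C)=O)cc2)c2ccc(OC(C)=O)cc2)c2c1C(=O)C[C@@H](c1ccc(OC(C)=O)cc1)O2
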